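The route rests on cutting C7–C6, the bond between the side-chain CH2 and the fully substituted peroxy carbon C6 of the 1,2-dioxane ring. C6 carries CH3 and CH2R, groups too alike for steric control, so the bond is made while C6 is sp2. A stereoretentive Negishi coupling joins the (R)-2-methyl-10-phenyldecylzinc reagent to an (E)-alkenyl iodide carrying C3–C6 and the C4 stereocentre. The resulting E-alkene stores the CH3/CH2R difference as geometry. A 6-endo, anti iodoperoxidation from a C3 hydroperoxy acetal then translates it into the C6 configuration, and axial acetate addition to the C3 peroxycarbenium ion completes the all-cis ring.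

Key step: step 9

Numbering used: ring O1, O2, C3 (bears CH2CO2H), C4 (bears CH3), C5, C6 (quaternary). Side chain C7 (CH2), C8 (bears CH3), then C9 onward to the phenyl group.
Remark: 19, 20 and 21 are carried as mixtures of epimers at the acetal carbon C3. This carbon becomes planar in step 15, so their SMILES leave it open.

Step 1
Reactants: 1 (S)-3-bromo-2-methylpropan-1-ol
Product: 2 (S)-(3-bromo-2-methylpropoxy)(tert-butyl)dimethylsilane
Conditions: TBSCl, imidazole, CH2Cl2, 0 °C to rt
Reagents that add atoms: tert-butyldimethylsilyl chloride, CC(C)(C)[Si](C)(C)Cl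
Why: Imidazole-promoted silylation of a primary alcohol leaves the stereocentre untouched and keeps an alkoxide from closing to achiral 3-methyloxetane in the next step.

Step 2
Reactants: 3 (7-bromoheptyl)benzene; 2 (S)-(3-bromo-2-methylpropoxy)(tert-butyl)dimethylsilane
Product: 5 tert-butyldimethyl{[(2R)-2-methyl-10-phenyldecyl]oxy}silane, via 7-phenylheptylmagnesium bromide 4 (not isolated)
Conditions: 3, Mg, THF, 40 °C; then 2, Li2CuCl4 (3 mol %), NMP, THF, 0 °C to rt
Reagents that add atoms: none
Why: Copper-catalysed cross-coupling of a Grignard reagent with a primary alkyl bromide forms the C9–C10 bond at a CH2 group, so the neighbouring stereocentre (future C8) passes through unchanged and only its descriptor changes.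

Step 3
Reactants: 5 tert-butyldimethyl{[(2R)-2-methyl-10-phenyldecyl]oxy}silane
Product: 6 [(9R)-10-bromo-9-methyldecyl]benzene
Conditions: Ph3PBr2, CH2Cl2, 0 °C to rt
Reagents that add atoms: dibromotriphenylphosphorane, BrP(Br)(c1ccccc1)(c1ccccc1)c1ccccc1
Why: Appel-type bromination applied directly to the silyl ether turns the Si–O–CH2 unit into an alkoxyphosphonium ion, which bromide opens by SN2 at the primary carbon, away from the stereocentre.

Step 4
Reactants: 7 methyl (R)-3-hydroxy-2-methylpropanoate
Product: 8 methyl (R)-3-[(tert-butyldimethylsilyl)oxy]-2-methylpropanoate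
Conditions: TBSCl, imidazole, DMF, rt
Reagents that add atoms: tert-butyldimethylsilyl chloride, CC(C)(C)[Si](C)(C)Cl
Why: Standard silylation of the primary alcohol protects the future C3 oxygen without touching the stereocentre (future C4).

Step 5
Reactants: 8 methyl (R)-3-[(tert-butyldimethylsilyl)oxy]-2-methylpropanoate
Product: 9 (R)-3-[(tert-butyldimethylsilyl)oxy]-2-methylpropanal
Conditions: i-Bu2AlH (1.05 equiv), CH2Cl2, −78 °C; aqueous potassium sodium tartrate
Reagents that add atoms: none
Why: Partial ester reduction at low temperature stops at the tetrahedral aluminium hemiacetal, which releases the aldehyde only on work-up, and the α-stereocentre survives because no base is present.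

Step 6
Reactants: 9 (R)-3-[(tert-butyldimethylsilyl)oxy]-2-methylpropanal
Product: 10 (S)-tert-butyl[(4,4-dibromo-2-methylbut-3-en-1-yl)oxy]dimethylsilane
Conditions: CBr4, PPh3, 2,6-lutidine, CH2Cl2, 0 °C
Reagents that add atoms: carbon tetrabromide, BrC(Br)(Br)Br
Why: This is the first stage of the Corey–Fuchs alkyne synthesis, a Wittig-type dibromomethylenation under buffered conditions that do not enolise the aldehyde.

Step 7
Reactants: 10 (S)-tert-butyl[(4,4-dibromo-2-methylbut-3-en-1-yl)oxy]dimethylsilane
Product: 12 (S)-tert-butyldimethyl[(2-methylpent-3-yn-1-yl)oxy]silane, via lithium acetylide 11 (not isolated)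
Conditions: n-BuLi (2.1 equiv), THF, −78 to 0 °C; then MeI, −78 °C to rt
Reagents that add atoms: iodomethane, C[I]
Why: In the second stage of the Corey–Fuchs sequence, bromine–lithium exchange, a Fritsch–Buttenberg–Wiechell 1,2-shift and deprotonation give acetylide 11, which iodomethane alkylates at carbon to install the future C6 methyl group.

Step 8
Reactants: 12 (S)-tert-butyldimethyl[(2-methylpent-3-yn-1-yl)oxy]silane
Product: 14 (S,E)-tert-butyl[(4-iodo-2-methylpent-3-en-1-yl)oxy]dimethylsilane, via alkenylzirconocene chloride 13 (not isolated)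
Conditions: Cp2Zr(H)Cl (2 equiv), THF, 45 °C; then I2, 0 °C
Reagents that add atoms: iodine, [I][I]
Why: In this hydrozirconation–iodinolysis, syn addition of Zr–H, equilibrated by excess reagent so that zirconium sits on the less hindered methyl-bearing carbon C6, is followed by iodinolysis with retention to give the E iodide with CH3 cis and iodine trans to C4.

Step 9
Reactants: 6 [(9R)-10-bromo-9-methyldecyl]benzene; 14 (S,E)-tert-butyl[(4-iodo-2-methylpent-3-en-1-yl)oxy]dimethylsilane
Product: 16 tert-butyldimethyl{[(2S,3E,6R)-2,4,6-trimethyl-14-phenyltetradec-3-en-1-yl]oxy}silane, via [(2R)-2-methyl-10-phenyldecyl]zinc bromide 15 (not isolated)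
Conditions: 6, Zn dust, I2 (5 mol %), DMA, 80 °C; then 14, Pd(dppf)Cl2 (4 mol %), THF–DMA, 40 °C
Reagents that add atoms: none
Why: Zinc inserts into the C–Br bond of 6 to give 15; zerovalent palladium, formed from Pd(dppf)Cl2 by 15, adds oxidatively to the C(sp2)–I bond of 14, takes over the C7 methylene group by transmetalation and forms the C7–C6 bond by reductive elimination. The closest known reaction type is the Negishi alkyl–alkenyl cross-coupling. No ring is closed and no stereocentre is created; the new stereochemical element is the E C5=C6 double bond, controlled by the geometry of 14 because oxidative addition and reductive elimination at an alkenyl carbon proceed with retention. The step needs reductive elimination to outrun β-hydride elimination at the β-branched alkylpalladium stage, which the wide bite angle of dppf secures, and it needs both existing stereocentres to survive, which they do because C8 is β to zinc and C4 carries no acidic hydrogen. In one operation the two halves are joined at the carbon that becomes the quaternary C6, with CH3 fixed cis and C7 trans to C4, the information that step 13 converts into the C6 configuration.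

Step 10
Reactants: 16 tert-butyldimethyl{[(2S,3E,6R)-2,4,6-trimethyl-14-phenyltetradec-3-en-1-yl]oxy}silane
Product: 17 (2S,3E,6R)-2,4,6-trimethyl-14-phenyltetradec-3-en-1-ol
Conditions: Bu4NF, THF, 0 °C to rt
Reagents that add atoms: none
Why: Fluoride-induced desilylation is driven by the Si–F bond, and the alkene and both stereocentres are inert to it.

Step 11
Reactants: 17 (2S,3E,6R)-2,4,6-trimethyl-14-phenyltetradec-3-en-1-ol
Product: 18 (2S,3E,6R)-2,4,6-trimethyl-14-phenyltetradec-3-enal
Conditions: Dess–Martin periodinane, pyridine, CH2Cl2, 0 °C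
Reagents that add atoms: none
Why: Dess–Martin oxidation under buffered, non-basic conditions is chosen so that the β,γ-unsaturated α-methyl aldehyde neither epimerises at C4 nor moves its double bond into conjugation.

Step 12
Reactants: 18 (2S,3E,6R)-2,4,6-trimethyl-14-phenyltetradec-3-enal
Product: 19 (2S,3E,6R)-1-methoxy-2,4,6-trimethyl-14-phenyltetradec-3-en-1-yl hydroperoxide (C3 epimers)
Conditions: anhydrous H2O2 in Et2O, MeOH, pyridinium p-toluenesulfonate (10 mol %), CH2Cl2, 0 °C
Reagents that add atoms: hydrogen peroxide, OO; methanol, CO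
Why: In this acid-catalysed perhydrolytic acetalisation the methoxy oxocarbenium ion of the aldehyde is captured by H2O2, the better nucleophile through the α-effect, and the new C3 centre forms as a mixture that does not matter because step 15 planarises it.

Step 13
Reactants: 19 (2S,3E,6R)-1-methoxy-2,4,6-trimethyl-14-phenyltetradec-3-en-1-yl hydroperoxide (C3 epimers)
Product: 20 (4R,5S,6R)-5-iodo-3-methoxy-4,6-dimethyl-6-[(2R)-2-methyl-10-phenyldecyl]-1,2-dioxane (C3 epimers)
Conditions: N-iodosuccinimide, CH2Cl2, 0 °C, dark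
Reagents that add atoms: N-iodosuccinimide, O=C1CCC(=O)N1I
Why: In this halonium-induced cyclisation of an unsaturated hydroperoxy acetal (cycloperoxyiodination) the terminal peroxide oxygen opens the iodonium ion at the tertiary carbon C6 (Markovnikov, 6-endo) anti to iodine through a chair in which allylic 1,3-strain keeps C4–H next to the C6 methyl group, so the E geometry places C6–CH3 axial and C7 equatorial, C4–CH3 stays equatorial, and C6 (R) and C5 (S) are set relative to C4.

Step 14
Reactants: 20 (4R,5S,6R)-5-iodo-3-methoxy-4,6-dimethyl-6-[(2R)-2-methyl-10-phenyldecyl]-1,2-dioxane (C3 epimers)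
Product: 21 (4S,6R)-3-methoxy-4,6-dimethyl-6-[(2R)-2-methyl-10-phenyldecyl]-1,2-dioxane (C3 epimers)
Conditions: Bu3SnH (3 equiv, 1 M), Et3B (0.2 equiv), trace air, toluene, −20 °C
Reagents that add atoms: none
Why: In this radical-chain hydrodeiodination with a tin hydride, known for iodoalkyl peroxides, the secondary C5 radical lies in the ring where its orbital cannot align with the O–O or the C6–O1 bond, so hydrogen transfer from concentrated Bu3SnH at low temperature should outrun ring opening, and the C5 centre disappears while C4 and C6 stay.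

Step 15
Reactants: 21 (4S,6R)-3-methoxy-4,6-dimethyl-6-[(2R)-2-methyl-10-phenyldecyl]-1,2-dioxane (C3 epimers)
Product: 22 methyl 2-{(3S,4S,6R)-4,6-dimethyl-6-[(2R)-2-methyl-10-phenyldecyl]-1,2-dioxan-3-yl}acetate
Conditions: 1-(tert-butyldimethylsilyloxy)-1-methoxyethene (2 equiv), Me3SiOTf (0.3 equiv), CH2Cl2, −78 °C
Reagents that add atoms: 1-(tert-butyldimethylsilyloxy)-1-methoxyethene, C=C(OC)O[Si](C)(C)C(C)(C)C
Why: In this Mukaiyama-type addition of a silyl ketene acetal to the peroxycarbenium ion formed by loss of methoxide from C3, the ion reacts through the half-chair that keeps C4–CH3 and C7 equatorial (the other would make them syn-diaxial), and the stereoelectronically preferred axial attack puts the acetate chain cis to C4–CH3, which sets C3 (S) from both epimers of 21.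

Step 16
Reactants: 22 methyl 2-{(3S,4S,6R)-4,6-dimethyl-6-[(2R)-2-methyl-10-phenyldecyl]-1,2-dioxan-3-yl}acetate
Product: 23 2-{(3S,4S,6R)-4,6-dimethyl-6-[(2R)-2-methyl-10-phenyldecyl]-1,2-dioxan-3-yl}acetic acid
Conditions: LiOH, THF–H2O, 0 °C; then 1 M HCl to pH 3
Reagents that add atoms: lithium hydroxide, [Li+].[OH-]
Why: Mild saponification of the methyl ester at low temperature, a standard operation on 1,2-dioxane-3-acetates, cleaves the acyl–oxygen bond faster than the β-peroxy ester can undergo retro-oxa-Michael opening, so no stereocentre is touched.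

Compound list
1 | (S)-3-bromo-2-methylpropan-1-ol | C[C@H](CBr)CO | starting material
2 | (S)-(3-bromo-2-methylpropoxy)(tert-butyl)dimethylsilane | C[C@H](CBr)CO[Si](C)(C)C(C)(C)C | intermediate
3 | (7-bromoheptyl)benzene | BrCCCCCCCc1ccccc1 | starting material
4 | 7-phenylheptylmagnesium bromide | Br[Mg]CCCCCCCc1ccccc1 | intermediate
5 | tert-butyldimethyl{[(2R)-2-methyl-10-phenyldecyl]oxy}silane | C[C@H](CCCCCCCCc1ccccc1)CO[Si](C)(C)C(C)(C)C | intermediate
6 | [(9R)-10-bromo-9-methyldecyl]benzene | C[C@H](CCCCCCCCc1ccccc1)CBr | intermediate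
7 | methyl (R)-3-hydroxy-2-methylpropanoate | COC(=O)[C@H](C)CO | starting material
8 | methyl (R)-3-[(tert-butyldimethylsilyl)oxy]-2-methylpropanoate | COC(=O)[C@H](C)CO[Si](C)(C)C(C)(C)C | intermediate
9 | (R)-3-[(tert-butyldimethylsilyl)oxy]-2-methylpropanal | O=C[C@H](C)CO[Si](C)(C)C(C)(C)C | intermediate
10 | (S)-tert-butyl[(4,4-dibromo-2-methylbut-3-en-1-yl)oxy]dimethylsilane | BrC(Br)=C[C@H](C)CO[Si](C)(C)C(C)(C)C | intermediate
11 | lithium acetylide of (S)-tert-butyl[(2-methylbut-3-yn-1-yl)oxy]dimethylsilane | [Li]C#C[C@H](C)CO[Si](C)(C)C(C)(C)C | intermediate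
12 | (S)-tert-butyldimethyl[(2-methylpent-3-yn-1-yl)oxy]silane | CC#C[C@H](C)CO[Si](C)(C)C(C)(C)C | intermediate
13 | (E)-alkenylzirconocene chloride with zirconium on C6, trans to C4 | C/C([Zr](Cl)(C1C=CC=C1)C1C=CC=C1)=C\[C@H](C)CO[Si](C)(C)C(C)(C)C | intermediate
14 | (S,E)-tert-butyl[(4-iodo-2-methylpent-3-en-1-yl)oxy]dimethylsilane | C/C(I)=C\[C@H](C)CO[Si](C)(C)C(C)(C)C | intermediate
15 | [(2R)-2-methyl-10-phenyldecyl]zinc bromide | C[C@H](CCCCCCCCc1ccccc1)C[Zn]Br | intermediate
16 | tert-butyldimethyl{[(2S,3E,6R)-2,4,6-trimethyl-14-phenyltetradec-3-en-1-yl]oxy}silane | C[C@H](CCCCCCCCc1ccccc1)C/C(C)=C/[C@H](C)CO[Si](C)(C)C(C)(C)C | intermediate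
17 | (2S,3E,6R)-2,4,6-trimethyl-14-phenyltetradec-3-en-1-ol | C[C@H](CCCCCCCCc1ccccc1)C/C(C)=C/[C@H](C)CO | intermediate
18 | (2S,3E,6R)-2,4,6-trimethyl-14-phenyltetradec-3-enal | C[C@H](CCCCCCCCc1ccccc1)C/C(C)=C/[C@H](C)C=O | intermediate
19 | (2S,3E,6R)-1-methoxy-2,4,6-trimethyl-14-phenyltetradec-3-en-1-yl hydroperoxide (C3 epimers) | C[C@H](CCCCCCCCc1ccccc1)C/C(C)=C/[C@H](C)C(OC)OO | intermediate
20 | (4R,5S,6R)-5-iodo-3-methoxy-4,6-dimethyl-6-[(2R)-2-methyl-10-phenyldecyl]-1,2-dioxane (C3 epimers) | C[C@H](CCCCCCCCc1ccccc1)C[C@]1(C)[C@@H](I)[C@H](C)C(OC)OO1 | intermediate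
21 | (4S,6R)-3-methoxy-4,6-dimethyl-6-[(2R)-2-methyl-10-phenyldecyl]-1,2-dioxane (C3 epimers) | C[C@H](CCCCCCCCc1ccccc1)C[C@]1(C)C[C@H](C)C(OC)OO1 | intermediate
22 | methyl 2-{(3S,4S,6R)-4,6-dimethyl-6-[(2R)-2-methyl-10-phenyldecyl]-1,2-dioxan-3-yl}acetate | C[C@H](CCCCCCCCc1ccccc1)C[C@]1(C)C[C@H](C)[C@H](CC(=O)OC)OO1 | intermediate
23 | 2-{(3S,4S,6R)-4,6-dimethyl-6-[(2R)-2-methyl-10-phenyldecyl]-1,2-dioxan-3-yl}acetic acid | C[C@H](CCCCCCCCc1ccccc1)C[C@]1(C)C[C@H](C)[C@H](CC(=O)O)OO1 | target

Total steps: 16. Longest linear sequence: 13 steps (steps 4 to 16, from 7 to 23).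

Steps most likely to fail

Step 13. Three things may go wrong:
- Closure may occur in the 5-exo mode at C5.
- The methoxy oxygen may attack the iodonium ion, followed by methoxy migration.
- The iodine reagent may oxidise the hydroperoxide.

Step 12. The acid may epimerise C4 or move the double bond into conjugation, or perhydrolysis may run on to the geminal bis-hydroperoxide.

The fallback sets out from 18 and comes back at 20.
- Acid-free addition of ethereal H2O2 should give (2S,3E,6R)-1-hydroperoxy-2,4,6-trimethyl-14-phenyltetradec-3-en-1-ol F1.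
- N-iodosuccinimide should close F1 by the same chair to (4R,5S,6R)-5-iodo-4,6-dimethyl-6-[(2R)-2-methyl-10-phenyldecyl]-1,2-dioxan-3-ol F2.
- Only then is the ring hemiacetal exchanged with MeOH and pyridinium p-toluenesulfonate to 20. At that point C4 is held in the ring and the alkene is gone.

Step 14. Stannyl radicals may attack the O–O bond, or the β-peroxy radical may open the ring before hydrogen transfer.

The fallback sets out from 19 and comes back at 21, bypassing 20.
- Cycloperoxymercuration with Hg(OAc)2 in CH2Cl2 is reversible, follows Markovnikov orientation and goes by anti addition through the same chair. It should give acetoxy{(4R,5S,6R)-3-methoxy-4,6-dimethyl-6-[(2R)-2-methyl-10-phenyldecyl]-1,2-dioxan-5-yl}mercury F3.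
- Alkaline NaBH4 then replaces mercury by hydrogen through an alkylmercury hydride chain. This chain contains no species that attacks peroxides.

Further compounds
F1 | step 12 | (2S,3E,6R)-1-hydroperoxy-2,4,6-trimethyl-14-phenyltetradec-3-en-1-ol (C3 epimers) | C[C@H](CCCCCCCCc1ccccc1)C/C(C)=C/[C@H](C)C(O)OO
F2 | step 12 | (4R,5S,6R)-5-iodo-4,6-dimethyl-6-[(2R)-2-methyl-10-phenyldecyl]-1,2-dioxan-3-ol (C3 epimers) | C[C@H](CCCCCCCCc1ccccc1)C[C@]1(C)[C@@H](I)[C@H](C)C(O)OO1
F3 | step 14 | acetoxy{(4R,5S,6R)-3-methoxy-4,6-dimethyl-6-[(2R)-2-methyl-10-phenyldecyl]-1,2-dioxan-5-yl}mercury (C3 epimers) | C[C@H](CCCCCCCCc1ccccc1)C[C@]1(C)[C@@H]([Hg]OC(C)=O)[C@H](C)C(OC)OO1
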